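**Retrosynthetic overview**
- The target, 3,4,7-tribromo-2-chloro-1H-indole, is traced back to 4,7-dibromo-1H-indole: C3–Br by electrophilic bromination, C2–Cl by carbamate-directed C2 deprotonation and Cl+ transfer, N-Boc removed last.
- 4,7-Dibromoindole comes from its 2-carboxylic ester by saponification and protodecarboxylation; the ester carbon marks the position that later takes chlorine.
- The indole-2-carboxylate is disconnected at N1–C7a: a vinyl nitrene from a (Z)-2-azidocinnamate closes the pyrrole ring (N1, C2, C3, C3a, C7a) onto the intact benzene ring. This is the only ring formed.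
- Feature used: C7a is ortho to C3a, and the other ortho neighbour of C3a, C4, carries bromine. A nitrogen held on C3a through C3–C2 therefore finds one aryl C–H only, and the 2,5-dibromo pattern of the aldehyde becomes the 4,7-pattern of the indole.
- The azidocinnamate comes from 2,5-dibromobenzaldehyde and methyl azidoacetate by condensation.

Key step: step 2

Remark on the chemistry: the target is planar and has no stereogenic element, so it is achiral and no enantiomer question arises; the route makes the one constitution drawn.

Step 1
Reactants: 1 2,5-dibromobenzaldehyde; 2 methyl azidoacetate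
Product: 3 methyl (Z)-2-azido-3-(2,5-dibromophenyl)prop-2-enoate
Conditions: NaOMe (excess), 2 (excess), MeOH, −15 → 0 °C; cold aq. NH4Cl quench
Reagents that add atoms: none
Why: Knoevenagel-type aldol condensation, in which the azidoacetate enolate adds to the non-enolisable aldehyde and E1cB loss of hydroxide should give the Z alkene (aryl trans to the ester, azide cis to the ring), the low temperature keeping the azide intact.

Step 2
Reactants: 3 methyl (Z)-2-azido-3-(2,5-dibromophenyl)prop-2-enoate
Product: 5 methyl 4,7-dibromo-1H-indole-2-carboxylate, via azirine ester 4 (not isolated)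
Conditions: xylenes, 140 °C, slow addition of 3 into the hot solvent (dilute), N2
Reagents that add atoms: none
Why: On heating, the vinyl azide should lose N2 to give the 2H-azirine 4, which opens reversibly to the singlet vinyl nitrene. The nitrene nitrogen then bonds to the ortho ring carbon in a five-atom, 6π-electrocyclic closure, so the pyrrole ring forms through the N1–C7a bond as a 7aH-indole, and a 1,5-hydrogen shift to nitrogen restores aromaticity. The closest known reaction is the Hemetsberger–Knittel indole synthesis, of which this is a direct application. No stereocentre is formed; the Z geometry places the nitrogen next to the ring, and the azirine equilibrium would feed any E isomer into the same pathway. The selectivity required is between the two ortho positions of the aryl group, and it is secured by the substrate because one of them already carries bromine, leaving a single C–H for the nitrene and hence only the 4,7-dibromo isomer. No metal is involved, so both C–Br bonds should survive, and dilution suppresses intermolecular nitrene reactions.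

Step 3
Reactants: 5 methyl 4,7-dibromo-1H-indole-2-carboxylate
Product: 6 4,7-dibromo-1H-indole-2-carboxylic acid
Conditions: LiOH·H2O, THF/MeOH/H2O, 50 °C; then 1 M HCl
Reagents that add atoms: lithium hydroxide, [Li+].[OH-] (oxygen of the carboxyl OH)
Why: Saponification of the methyl ester, to which the aryl bromides and the indole N–H are inert, with the acid expected to precipitate on acidification.

Step 4
Reactants: 6 4,7-dibromo-1H-indole-2-carboxylic acid
Product: 7 4,7-dibromo-1H-indole
Conditions: Cu powder (cat.), quinoline, 210 °C, N2, short reaction time
Reagents that add atoms: none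
Why: Copper-mediated thermal protodecarboxylation of an indole-2-carboxylic acid in quinoline, the standard way to remove the C2 carboxyl left by a Hemetsberger synthesis; without added ligand or strong base the aryl bromides should remain in place.

Step 5
Reactants: 7 4,7-dibromo-1H-indole
Product: 9 tert-butyl 3,4,7-tribromo-1H-indole-1-carboxylate, via 3,4,7-tribromo-1H-indole 8 (not isolated)
Conditions: NBS (1.0 equiv), THF, 0 °C; then Boc2O, DMAP (cat.), Et3N, 0 °C → rt
Reagents that add atoms: N-bromosuccinimide, O=C1CCC(=O)N1Br; di-tert-butyl dicarbonate, CC(C)(C)OC(=O)OC(=O)OC(C)(C)C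
Why: Electrophilic aromatic bromination at C3, the most nucleophilic position of the indole, followed in the same flask by DMAP-catalysed N-acylation with Boc2O, so that the sensitive 3-bromo N–H indole need not be isolated.

Step 6
Reactants: 9 tert-butyl 3,4,7-tribromo-1H-indole-1-carboxylate
Product: 11 tert-butyl 3,4,7-tribromo-2-chloro-1H-indole-1-carboxylate, via 2-lithio carbamate 10 (not isolated)
Conditions: LDA (commercial solution, 1.15 equiv), THF, −78 °C; then C2Cl6, −78 → −40 °C
Reagents that add atoms: hexachloroethane, ClC(Cl)(Cl)C(Cl)(Cl)Cl; lithium diisopropylamide, [Li+].CC(C)[N-]C(C)C (lithium of intermediate 10 only)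
Why: Carbamate-directed deprotonation of C2–H, the only pyrrole C–H left and acidified by the N-Boc group and the C3 bromine, by an amide base that cannot undergo bromine–lithium exchange, followed by electrophilic chlorination of the 2-lithio species through chlorine transfer from hexachloroethane.

Step 7
Reactants: 11 tert-butyl 3,4,7-tribromo-2-chloro-1H-indole-1-carboxylate
Product: 12 3,4,7-tribromo-2-chloro-1H-indole
Conditions: K2CO3 (0.3 equiv), MeOH/THF, rt; aq. NH4Cl work-up
Reagents that add atoms: none
Why: Base-catalysed methanolysis of the N-carbamate, easy because the tetrahalogenated indolide is a good leaving group, under non-acidic conditions that spare the 2-chloro-3-bromo unit.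

**Compound list**
1 | 2,5-dibromobenzaldehyde | O=Cc1cc(Br)ccc1Br | starting material
2 | methyl azidoacetate | COC(=O)CN=[N+]=[N-] | starting material
3 | methyl (Z)-2-azido-3-(2,5-dibromophenyl)prop-2-enoate | COC(=O)/C(N=[N+]=[N-])=C/c1cc(Br)ccc1Br | intermediate
4 | methyl 2-(2,5-dibromophenyl)-2H-azirine-3-carboxylate (racemic) | COC(=O)C1=NC1c1cc(Br)ccc1Br | intermediate (not isolated)
5 | methyl 4,7-dibromo-1H-indole-2-carboxylate | COC(=O)c1cc2c(Br)ccc(Br)c2[nH]1 | intermediate
6 | 4,7-dibromo-1H-indole-2-carboxylic acid | OC(=O)c1cc2c(Br)ccc(Br)c2[nH]1 | intermediate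
7 | 4,7-dibromo-1H-indole | Brc1ccc(Br)c2[nH]ccc12 | intermediate
8 | 3,4,7-tribromo-1H-indole | Brc1c[nH]c2c(Br)ccc(Br)c12 | intermediate (not isolated)
9 | tert-butyl 3,4,7-tribromo-1H-indole-1-carboxylate | CC(C)(C)OC(=O)n1cc(Br)c2c(Br)ccc(Br)c21 | intermediate
10 | tert-butyl 3,4,7-tribromo-2-lithio-1H-indole-1-carboxylate | [Li]c1c(Br)c2c(Br)ccc(Br)c2n1C(=O)OC(C)(C)C | intermediate (not isolated)
11 | tert-butyl 3,4,7-tribromo-2-chloro-1H-indole-1-carboxylate | CC(C)(C)OC(=O)n1c(Cl)c(Br)c2c(Br)ccc(Br)c21 | intermediate
12 | 3,4,7-tribromo-2-chloro-1H-indole | Clc1[nH]c2c(Br)ccc(Br)c2c1Br | target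

Total step count: 7. Longest linear sequence: 7 steps (1 → 12).

**Steps most likely to fail**

Step 6. The amide base may remove a benzenoid proton next to bromine, the 2-lithio species may pass on or lose bromine (halogen migration, aryne formation), or the carbamate may shift to C2 on warming. The fallback avoids organometallic intermediates and introduces C2–Cl before C3–Br. It sets out from 7 and returns at 12. Indole 7 would be oxidised with pyridinium tribromide in aqueous tert-butanol to 3,3,4,7-tetrabromo-1,3-dihydro-2H-indol-2-one F1. Zinc in acetic acid at room temperature should reduce this to 4,7-dibromo-1,3-dihydro-2H-indol-2-one F2. Deoxychlorination of the lactam with POCl3 (N,N-diethylaniline, toluene, 90 °C) would give 4,7-dibromo-2-chloro-1H-indole F3. Bromination of F3 at C3 with NBS in DMF at 0 °C would then give 12 directly.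

Step 4. At 210 °C with copper present, reductive loss of bromine, Ullmann-type coupling of an aryl bromide with the indole N–H, or charring before CO2 is lost may compete. The fallback removes the C2 carbon as carbon monoxide instead of carbon dioxide. It sets out from 5 and returns at 7. Ester 5 would be reduced with DIBAL-H (THF, −78 → 0 °C) to (4,7-dibromo-1H-indol-2-yl)methanol F4. Oxidation with MnO2 (CH2Cl2, rt) should give 4,7-dibromo-1H-indole-2-carbaldehyde F5. Tsuji–Wilkinson decarbonylation of F5 with stoichiometric RhCl(PPh3)3 in refluxing toluene would give 7.

Step 1. Base-induced breakdown of the azidoacetate anion (loss of N2) may outrun condensation with the ortho-hindered aldehyde, and the reaction may stop at the aldol stage. The fallback separates C–C bond formation from alkene formation. It sets out from 1 and 2 and returns at 3. Aldol addition at −30 °C with short contact time (NaOMe, MeOH, acetic acid quench) would allow isolation of methyl 2-azido-3-(2,5-dibromophenyl)-3-hydroxypropanoate F6. Treatment with MsCl and Et3N in CH2Cl2 at 0 °C should convert it into methyl 2-azido-3-(2,5-dibromophenyl)-3-[(methylsulfonyl)oxy]propanoate F7, which is expected to eliminate in the same flask under the amine base to give 3.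

**Further compounds**
F1 | step 6 | 3,3,4,7-tetrabromo-1,3-dihydro-2H-indol-2-one | O=C1Nc2c(Br)ccc(Br)c2C1(Br)Br
F2 | step 6 | 4,7-dibromo-1,3-dihydro-2H-indol-2-one | O=C1Cc2c(Br)ccc(Br)c2N1
F3 | step 6 | 4,7-dibromo-2-chloro-1H-indole | Clc1cc2c(Br)ccc(Br)c2[nH]1
F4 | step 4 | (4,7-dibromo-1H-indol-2-yl)methanol | OCc1cc2c(Br)ccc(Br)c2[nH]1
F5 | step 4 | 4,7-dibromo-1H-indole-2-carbaldehyde | O=Cc1cc2c(Br)ccc(Br)c2[nH]1
F6 | step 1 | methyl 2-azido-3-(2,5-dibromophenyl)-3-hydroxypropanoate (racemic, mixture of diastereomers) | COC(=O)C(N=[N+]=[N-])C(O)c1cc(Br)ccc1Br
F7 | step 1 | methyl 2-azido-3-(2,5-dibromophenyl)-3-[(methylsulfonyl)oxy]propanoate (racemic, mixture of diastereomers) | COC(=O)C(N=[N+]=[N-])C(OS(C)(=O)=O)c1cc(Br)ccc1Br
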